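**Strategy.** The carbocycle is numbered C1 = CHOH, C2 = CMe2, C3 = CH bearing the side chain, C4 = C(=CH2), C5, C6. The key step exploits the 1,3-placement of C2 and C4 about C3. At the ketone oxidation level, C2–C3–C4 are the α′-carbon, carbonyl carbon and α-carbon of methyl 4-methyl-3-oxopentanoate, and C5–C6–C1 is methyl acrylate. One base-mediated Michael–Claisen annulation joins the two three-carbon pieces through C4–C5 and C1–C2 and sets the quaternary carbon. The β-keto ester then serves twice: its enol triflate takes the side chain by B-alkyl Suzuki coupling, and its ester carbon becomes the exocyclic methylene by reductive allylic transposition, which also sets C3.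

Key step: step 1

Assumption: (E)-3-methylpent-2-en-4-yn-1-ol and 1-(2-hydroxy-6-methylphenyl)ethanone are taken as purchasable; the ester-bearing carbon of 4 is enolisable and is drawn without configuration because it becomes sp2 in step 2.

**Step 1**
Reactants: 1 methyl 4-methyl-3-oxopentanoate; 2 methyl acrylate
Product: 4 methyl 3,3-dimethyl-2,4-dioxocyclohexane-1-carboxylate, via Michael adduct 3 (not isolated)
Conditions: t-BuOK (0.1 equiv), THF, 0 °C, slow addition of 2; then t-BuOK (2.5 equiv), 50 °C, same flask; aq HCl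
Reagents that add atoms: none
Why: Catalytic tert-butoxide generates the doubly stabilised enolate of 1, which adds in a Michael sense to 2 and so forms the future C4–C5 bond of the carbocycle (3). With excess base the isopropyl-side enolate of the ketone, reached by proton transfer, attacks the terminal ester in a Claisen (Dieckmann-type) acylation and forms the C1–C2 bond together with the quaternary carbon. The closest known reaction type is the consecutive Michael–Claisen [3+3] annulation of acetoacetates with acrylates or crotonates that gives cyclohexane-1,3-dione-4-carboxylates. The ring closes in the 6-exo-trig mode (carbanion onto the ester carbonyl, methoxide leaving). The only new stereocentre, the ester-bearing carbon, is enolisable and is erased in step 2, so nothing has to be controlled. The step needs C- over O-acylation and the α′-carbon over all other sites: the α-carbon and the glutarate CH2 could only close four-membered rings, the enol lactone from O-acylation reopens under alkoxide, and the excess base holds the product as its enolate, which blocks retro-Claisen opening of the non-enolisable 2,2-dimethyl-1,3-dione.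

**Step 2**
Reactants: 4 methyl 3,3-dimethyl-2,4-dioxocyclohexane-1-carboxylate
Product: 5 methyl 3,3-dimethyl-4-oxo-2-{[(trifluoromethyl)sulfonyl]oxy}cyclohex-1-ene-1-carboxylate
Conditions: Tf2O, i-Pr2NEt, CH2Cl2, −78 °C
Reagents that add atoms: trifluoromethanesulfonic anhydride, O=S(=O)(OS(=O)(=O)C(F)(F)F)C(F)(F)F
Why: Only the β-keto ester is enolised, so amine base and Tf2O should give the enol triflate (enol triflation) at the ring carbon that will carry the side chain, while the isolated ketone next to the quaternary carbon stays untouched at −78 °C.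

**Step 3**
Reactants: 6 (E)-3-methylpent-2-en-4-yn-1-ol
Product: 7 tert-butyl(dimethyl){[(2E)-3-methylpent-2-en-4-yn-1-yl]oxy}silane
Conditions: TBSCl, imidazole, CH2Cl2, 0 °C to rt
Reagents that add atoms: tert-butyldimethylsilyl chloride, CC(C)(C)[Si](C)(C)Cl
Why: Standard silylation of a primary allylic alcohol (silyl ether protection), needed so that only one primary allylic hydroxyl is free in step 8.

**Step 4**
Reactants: 7 tert-butyl(dimethyl){[(2E)-3-methylpent-2-en-4-yn-1-yl]oxy}silane
Product: 8 tert-butyl(dimethyl){[(2E)-3-methylpenta-2,4-dien-1-yl]oxy}silane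
Conditions: H2 (1 atm), Pd/CaCO3 poisoned with Pb(OAc)2, quinoline, hexane, rt
Reagents that add atoms: none
Why: Lindlar semi-hydrogenation: the terminal alkyne binds the poisoned palladium surface far better than the alkenes, so the enyne should stop at the conjugated diene with the E-trisubstituted alkene unchanged.

**Step 5**
Reactants: 5 methyl 3,3-dimethyl-4-oxo-2-{[(trifluoromethyl)sulfonyl]oxy}cyclohex-1-ene-1-carboxylate; 8 tert-butyl(dimethyl){[(2E)-3-methylpenta-2,4-dien-1-yl]oxy}silane
Product: 10 methyl 2-[(3E)-5-{[tert-butyl(dimethyl)silyl]oxy}-3-methylpent-3-en-1-yl]-3,3-dimethyl-4-oxocyclohex-1-ene-1-carboxylate, via alkylborane 9 (not isolated)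
Conditions: 8, 9-BBN-H, THF, 0 °C to rt; then 5, PdCl2(dppf), AsPh3, K3PO4, DMF–H2O, 50 °C
Reagents that add atoms: none
Why: B-alkyl Suzuki–Miyaura coupling: 9-BBN should add anti-Markovnikov to the monosubstituted terminus of the diene only, and the electron-poor enol triflate undergoes oxidative addition readily, as known for 2,6,6-trisubstituted cyclohexenyl triflates; the ketone, ester and silyl ether tolerate the mild base.

**Step 6**
Reactants: 10 methyl 2-[(3E)-5-{[tert-butyl(dimethyl)silyl]oxy}-3-methylpent-3-en-1-yl]-3,3-dimethyl-4-oxocyclohex-1-ene-1-carboxylate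
Product: 11 methyl (4S)-2-[(3E)-5-{[tert-butyl(dimethyl)silyl]oxy}-3-methylpent-3-en-1-yl]-4-hydroxy-3,3-dimethylcyclohex-1-ene-1-carboxylate
Conditions: (R)-2-methyl-CBS-oxazaborolidine (0.2 equiv), catecholborane, toluene, −78 to −40 °C; aq NaOH work-up
Reagents that add atoms: none
Why: Corey–Bakshi–Shibata reduction: the oxazaborolidine distinguishes the quaternary (large) from the methylene (small) flank of the ketone, so the (R)-catalyst should deliver hydride to the face that gives the (S)-carbinol by reagent control, and catecholborane leaves the enoate and the alkene alone at low temperature.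

**Step 7**
Reactants: 11 methyl (4S)-2-[(3E)-5-{[tert-butyl(dimethyl)silyl]oxy}-3-methylpent-3-en-1-yl]-4-hydroxy-3,3-dimethylcyclohex-1-ene-1-carboxylate
Product: 12 (1S)-3-[(3E)-5-{[tert-butyl(dimethyl)silyl]oxy}-3-methylpent-3-en-1-yl]-4-(hydroxymethyl)-2,2-dimethylcyclohex-3-en-1-ol
Conditions: i-Bu2AlH (4 equiv), CH2Cl2, −78 to 0 °C; aq potassium sodium tartrate
Reagents that add atoms: none
Why: DIBAL-H reduction of the conjugated ester to the primary allylic alcohol, with the silyl ether and both alkenes inert; the secondary alkoxide formed first is simply carried along.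

**Step 8**
Reactants: 12 (1S)-3-[(3E)-5-{[tert-butyl(dimethyl)silyl]oxy}-3-methylpent-3-en-1-yl]-4-(hydroxymethyl)-2,2-dimethylcyclohex-3-en-1-ol
Product: 15 (1S,3R)-3-[(3E)-5-{[tert-butyl(dimethyl)silyl]oxy}-3-methylpent-3-en-1-yl]-2,2-dimethyl-4-methylidenecyclohexan-1-ol, via sulfonylhydrazine 13 (not isolated), via allylic diazene 14 (not isolated)
Conditions: 2-nitrobenzenesulfonohydrazide (NBSH), PPh3, DEAD, THF, −30 °C, then rt
Reagents that add atoms: none
Why: Myers reductive 1,3-transposition: Mitsunobu N-alkylation of NBSH at the primary allylic carbon, loss of sulfinate and retro-ene loss of N2 from the allylic diazene should deliver hydrogen to C3 on the ring face anti to the pseudoaxial C2 methyl (the face of the axial C1–H in the half-chair with equatorial hydroxyl), which places the side chain cis to the hydroxyl (3R) by substrate control and leaves the exocyclic methylene.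

**Step 9**
Reactants: 15 (1S,3R)-3-[(3E)-5-{[tert-butyl(dimethyl)silyl]oxy}-3-methylpent-3-en-1-yl]-2,2-dimethyl-4-methylidenecyclohexan-1-ol
Product: 16 (1S,3R)-3-[(3E)-5-hydroxy-3-methylpent-3-en-1-yl]-2,2-dimethyl-4-methylidenecyclohexan-1-ol
Conditions: Bu4NF, THF, 0 °C to rt
Reagents that add atoms: none
Why: Fluoride-mediated desilylation; the exocyclic alkene, the trisubstituted alkene and the free secondary alcohol are stable to Bu4NF.

**Step 10**
Reactants: 17 1-(2-hydroxy-6-methylphenyl)ethan-1-one
Product: 18 4-hydroxy-5-methyl-2H-chromen-2-one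
Conditions: NaH, diethyl carbonate, toluene, reflux; aq HCl
Reagents that add atoms: diethyl carbonate, CCOC(=O)OCC
Why: Claisen-type C-acylation of the acetophenone enolate by diethyl carbonate followed by lactonisation onto the phenoxide, the standard synthesis of 4-hydroxycoumarins.

**Step 11**
Reactants: 16 (1S,3R)-3-[(3E)-5-hydroxy-3-methylpent-3-en-1-yl]-2,2-dimethyl-4-methylidenecyclohexan-1-ol; 18 4-hydroxy-5-methyl-2H-chromen-2-one
Product: 19 4-{[(2E)-5-[(1R,3S)-3-hydroxy-2,2-dimethyl-6-methylidenecyclohexyl]-3-methylpent-2-en-1-yl]oxy}-5-methyl-2H-chromen-2-one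
Conditions: PPh3, DIAD, THF, 0 °C to rt
Reagents that add atoms: none
Why: Mitsunobu etherification: the acidic 4-hydroxycoumarin is alkylated on O-4 by the alkoxyphosphonium of the unhindered primary allylic alcohol in an SN2 step that keeps the E-alkene, while the neopentyl-type secondary hydroxyl is too hindered to be activated.

**Compound list**
1 | methyl 4-methyl-3-oxopentanoate | COC(=O)CC(=O)C(C)C | starting material
2 | methyl acrylate | C=CC(=O)OC | starting material
3 | dimethyl 2-(2-methylpropanoyl)pentanedioate | COC(=O)CCC(C(=O)OC)C(=O)C(C)C | intermediate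
4 | methyl 3,3-dimethyl-2,4-dioxocyclohexane-1-carboxylate | COC(=O)C1CCC(=O)C(C)(C)C1=O | intermediate
5 | methyl 3,3-dimethyl-4-oxo-2-{[(trifluoromethyl)sulfonyl]oxy}cyclohex-1-ene-1-carboxylate | COC(=O)C1=C(OS(=O)(=O)C(F)(F)F)C(C)(C)C(=O)CC1 | intermediate
6 | (E)-3-methylpent-2-en-4-yn-1-ol | C#C/C(C)=C/CO | starting material
7 | tert-butyl(dimethyl){[(2E)-3-methylpent-2-en-4-yn-1-yl]oxy}silane | C#C/C(C)=C/CO[Si](C)(C)C(C)(C)C | intermediate
8 | tert-butyl(dimethyl){[(2E)-3-methylpenta-2,4-dien-1-yl]oxy}silane | C=C/C(C)=C/CO[Si](C)(C)C(C)(C)C | intermediate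
9 | 9-[(3E)-5-{[tert-butyl(dimethyl)silyl]oxy}-3-methylpent-3-en-1-yl]-9-borabicyclo[3.3.1]nonane | C(C/C(C)=C/CO[Si](C)(C)C(C)(C)C)B1C2CCCC1CCC2 | intermediate
10 | methyl 2-[(3E)-5-{[tert-butyl(dimethyl)silyl]oxy}-3-methylpent-3-en-1-yl]-3,3-dimethyl-4-oxocyclohex-1-ene-1-carboxylate | COC(=O)C1=C(CC/C(C)=C/CO[Si](C)(C)C(C)(C)C)C(C)(C)C(=O)CC1 | intermediate
11 | methyl (4S)-2-[(3E)-5-{[tert-butyl(dimethyl)silyl]oxy}-3-methylpent-3-en-1-yl]-4-hydroxy-3,3-dimethylcyclohex-1-ene-1-carboxylate | COC(=O)C1=C(CC/C(C)=C/CO[Si](C)(C)C(C)(C)C)C(C)(C)[C@@H](O)CC1 | intermediate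
12 | (1S)-3-[(3E)-5-{[tert-butyl(dimethyl)silyl]oxy}-3-methylpent-3-en-1-yl]-4-(hydroxymethyl)-2,2-dimethylcyclohex-3-en-1-ol | OCC1=C(CC/C(C)=C/CO[Si](C)(C)C(C)(C)C)C(C)(C)[C@@H](O)CC1 | intermediate
13 | N-{[(4S)-2-[(3E)-5-{[tert-butyl(dimethyl)silyl]oxy}-3-methylpent-3-en-1-yl]-4-hydroxy-3,3-dimethylcyclohex-1-en-1-yl]methyl}-2-nitrobenzenesulfonohydrazide | NN(CC1=C(CC/C(C)=C/CO[Si](C)(C)C(C)(C)C)C(C)(C)[C@@H](O)CC1)S(=O)(=O)c1ccccc1[N+](=O)[O-] | intermediate
14 | (1S)-3-[(3E)-5-{[tert-butyl(dimethyl)silyl]oxy}-3-methylpent-3-en-1-yl]-4-(diazenylmethyl)-2,2-dimethylcyclohex-3-en-1-ol | N=NCC1=C(CC/C(C)=C/CO[Si](C)(C)C(C)(C)C)C(C)(C)[C@@H](O)CC1 | intermediate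
15 | (1S,3R)-3-[(3E)-5-{[tert-butyl(dimethyl)silyl]oxy}-3-methylpent-3-en-1-yl]-2,2-dimethyl-4-methylidenecyclohexan-1-ol | C=C1CC[C@H](O)C(C)(C)[C@@H]1CC/C(C)=C/CO[Si](C)(C)C(C)(C)C | intermediate
16 | (1S,3R)-3-[(3E)-5-hydroxy-3-methylpent-3-en-1-yl]-2,2-dimethyl-4-methylidenecyclohexan-1-ol | C=C1CC[C@H](O)C(C)(C)[C@@H]1CC/C(C)=C/CO | intermediate
17 | 1-(2-hydroxy-6-methylphenyl)ethan-1-one | CC(=O)c1c(C)cccc1O | starting material
18 | 4-hydroxy-5-methyl-2H-chromen-2-one | Cc1cccc2oc(=O)cc(O)c12 | intermediate
19 | 4-{[(2E)-5-[(1R,3S)-3-hydroxy-2,2-dimethyl-6-methylidenecyclohexyl]-3-methylpent-2-en-1-yl]oxy}-5-methyl-2H-chromen-2-one | C=C1CC[C@H](O)C(C)(C)[C@@H]1CC/C(C)=C/COc1cc(=O)oc2cccc(C)c12 | target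

**Step count.** Total: 11 steps. Longest linear sequence: 8 steps (steps 1, 2, 5, 6, 7, 8, 9, 11).

**Steps most likely to fail**

Step 1. The acylation may run backwards (retro-Claisen opening of the non-enolisable dione by methoxide), and a second acrylate may add to the Michael adduct. The fallback sets out from 1 and uses acrolein in place of 2. Michael addition with catalytic DBU in THF at 0 °C should give methyl 2-(2-methylpropanoyl)-5-oxopentanoate F1. The isopropyl-side enolate of F1 should then close by intramolecular aldol addition (the classical α,α′-annulation, with no leaving alkoxide and hence no reverse acyl cleavage) to methyl 4-hydroxy-3,3-dimethyl-2-oxocyclohexane-1-carboxylate F2, forming the same two ring bonds. Dess–Martin periodinane in CH2Cl2 with NaHCO3 would oxidise F2, and the route is rejoined at 4.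

Step 8. Hydrogen delivery from the diazene may show poor facial selectivity, or the free hydroxyl may steer it to the wrong face by hydrogen bonding. The fallback sets out from 12 and replaces the retro-ene by hydride transfer from a π-allyl palladium formate on a substrate whose hydroxyl face is blocked. Methyl chloroformate and pyridine should acylate only the primary hydroxyl to give {(4S)-2-[(3E)-5-{[tert-butyl(dimethyl)silyl]oxy}-3-methylpent-3-en-1-yl]-4-hydroxy-3,3-dimethylcyclohex-1-en-1-yl}methyl methyl carbonate F3. TBSOTf and 2,6-lutidine would silylate the secondary hydroxyl to give the bis-silyl carbonate F4. Pd(OAc)2, PBu3 and NH4HCO2 in dioxane should deliver hydride to the more substituted allyl terminus from the palladium-bearing, less hindered face and give tert-butyl{[(1S,3R)-3-[(3E)-5-{[tert-butyl(dimethyl)silyl]oxy}-3-methylpent-3-en-1-yl]-2,2-dimethyl-4-methylidenecyclohexyl]oxy}dimethylsilane F5. Excess Bu4NF removes both silyl groups, and the route is rejoined at 16.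

Step 11. The ambident coumarin may be alkylated at O-2 (giving the 2-alkoxychromone) or at C-3, because the peri methyl group hinders O-4. The fallback sets out from 18 and reverses the polarity. POCl3 with Et3N at reflux should give 4-chloro-5-methyl-2H-chromen-2-one F6. The primary alkoxide of 16 (NaH, 1 equiv, THF–DMF, 0 °C) should then displace chloride by addition–elimination at C-4, which can only give the 4-O ether, and the route is rejoined at 19.

**Further compounds**
F1 | step 1 | methyl 2-(2-methylpropanoyl)-5-oxopentanoate | COC(=O)C(CCC=O)C(=O)C(C)C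
F2 | step 1 | methyl 4-hydroxy-3,3-dimethyl-2-oxocyclohexane-1-carboxylate | COC(=O)C1CCC(O)C(C)(C)C1=O
F3 | step 8 | {(4S)-2-[(3E)-5-{[tert-butyl(dimethyl)silyl]oxy}-3-methylpent-3-en-1-yl]-4-hydroxy-3,3-dimethylcyclohex-1-en-1-yl}methyl methyl carbonate | COC(=O)OCC1=C(CC/C(C)=C/CO[Si](C)(C)C(C)(C)C)C(C)(C)[C@@H](O)CC1
F4 | step 8 | {(4S)-4-{[tert-butyl(dimethyl)silyl]oxy}-2-[(3E)-5-{[tert-butyl(dimethyl)silyl]oxy}-3-methylpent-3-en-1-yl]-3,3-dimethylcyclohex-1-en-1-yl}methyl methyl carbonate | COC(=O)OCC1=C(CC/C(C)=C/CO[Si](C)(C)C(C)(C)C)C(C)(C)[C@@H](O[Si](C)(C)C(C)(C)C)CC1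
F5 | step 8 | tert-butyl{[(1S,3R)-3-[(3E)-5-{[tert-butyl(dimethyl)silyl]oxy}-3-methylpent-3-en-1-yl]-2,2-dimethyl-4-methylidenecyclohexyl]oxy}dimethylsilane | C=C1CC[C@H](O[Si](C)(C)C(C)(C)C)C(C)(C)[C@@H]1CC/C(C)=C/CO[Si](C)(C)C(C)(C)C
F6 | step 11 | 4-chloro-5-methyl-2H-chromen-2-one | Cc1cccc2oc(=O)cc(Cl)c12
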